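Everything rests on cutting ring C of the top epicatechin unit at the aryl ether bond O1–C8a. O1 only links the C2 carbinol carbon to the ring A carbon C8a, so C2, C3 and C4 can be set on an open chain and ring C closed last, in one operation, by intramolecular SNAr of the C2 alkoxide on a fluorine-bearing ortho carbon, with no stereocentre touched. The precursor is a syn C2 carbinol with O3 benzylated, the perbenzylated lower trimer bonded through its C8 to C4, and on C4 a 2-fluoro-4,6-bis(benzyloxy)phenyl group that already carries O5 and O7, so that only hydrogenolysis follows the ring closure.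

Key step: step 19

Remark 1: the three upper units are 2,3-cis, so (−)-epicatechin is bought beside (+)-catechin; (E)-3-(tributylstannyl)prop-2-en-1-ol is also taken as purchased.
Remark 2: the two fluorines that take no part in the ring closure are exchanged for benzyloxy groups already on 1,3,5-trifluorobenzene, where SNAr is easy; the leaving fluoride and the bond formed are unchanged.
Remark 3: "Tr" means the pentadeca-O-benzyl epicatechin-(4β→8)-epicatechin-(4β→8)-catechin residue, bonded through C8 of its upper unit (the trimer made in step 8 without its bromine).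

Step 1
Reactants: 1 (+)-catechin
Product: 2 5,7,3',4'-tetra-O-benzyl-(+)-catechin
Conditions: BnBr (4.4 equiv), K2CO3, DMF, 0 °C to rt
Reagents that add atoms: benzyl bromide, BrCc1ccccc1
Why: Williamson etherification in which K2CO3 deprotonates only the four phenols, which are benzylated, while the less acidic secondary 3-OH stays free and neither stereocentre is involved.

Step 2
Reactants: 2 5,7,3',4'-tetra-O-benzyl-(+)-catechin
Product: 3 3,5,7,3',4'-penta-O-benzyl-(+)-catechin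
Conditions: NaH, BnBr, Bu4NI (cat.), DMF, 0 °C to rt
Reagents that add atoms: benzyl bromide, BrCc1ccccc1
Why: Williamson etherification of the sodium alkoxide of the remaining 3-OH, after which only the ring A carbons of the lower unit can still react.

Step 3
Reactants: 4 (−)-epicatechin
Product: 5 5,7,3',4'-tetra-O-benzyl-(−)-epicatechin
Conditions: BnBr (4.4 equiv), K2CO3, DMF, 0 °C to rt
Reagents that add atoms: benzyl bromide, BrCc1ccccc1
Why: Williamson etherification of the four phenols under carbonate conditions that are too mild to open ring C or epimerise C2.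

Step 4
Reactants: 5 5,7,3',4'-tetra-O-benzyl-(−)-epicatechin
Product: 6 3,5,7,3',4'-penta-O-benzyl-(−)-epicatechin
Conditions: NaH, BnBr, Bu4NI (cat.), DMF, 0 °C to rt
Reagents that add atoms: benzyl bromide, BrCc1ccccc1
Why: Williamson etherification of the axial 3-alkoxide, which installs the O3 benzyl group that later directs the C4 couplings to the β face.

Step 5
Reactants: 6 3,5,7,3',4'-penta-O-benzyl-(−)-epicatechin
Product: 7 4β-(2-ethoxyethoxy)-3,5,7,3',4'-penta-O-benzyl-(−)-epicatechin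
Conditions: DDQ (2 equiv), 2-ethoxyethanol, CH2Cl2, rt
Reagents that add atoms: 2-ethoxyethanol, CCOCCO
Why: Benzylic oxidation in which DDQ abstracts hydride from C4 and the cation, stabilised by the trioxygenated ring A, is captured by the alcohol anti to the 3-benzyloxy group (4β), a centre that serves only as carrier of a leaving group.

Step 6
Reactants: 7 4β-(2-ethoxyethoxy)-3,5,7,3',4'-penta-O-benzyl-(−)-epicatechin
Product: 8 8-bromo-4β-(2-ethoxyethoxy)-3,5,7,3',4'-penta-O-benzyl-(−)-epicatechin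
Conditions: NBS (1.0 equiv), CH2Cl2, −20 °C
Reagents that add atoms: N-bromosuccinimide, O=C1CCC(=O)N1Br
Why: Electrophilic aromatic bromination at C8, the most reactive free carbon of a 5,7-dialkoxyflavan ring A, gives an electrophile that can no longer act as a nucleophile at C8 and carries the handle for step 9.

Step 7
Reactants: 7 4β-(2-ethoxyethoxy)-3,5,7,3',4'-penta-O-benzyl-(−)-epicatechin; 3 3,5,7,3',4'-penta-O-benzyl-(+)-catechin (3 equiv)
Product: 9 deca-O-benzyl epicatechin-(4β→8)-catechin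
Conditions: TMSOTf (0.2 equiv), CH2Cl2, −78 °C
Reagents that add atoms: none
Why: Lewis acid-promoted Friedel–Crafts flavan coupling in which TMSOTf ionises the C4 ether of 7 and C8 of 3, used in excess to suppress oligomerisation, attacks the C4 cation anti to the 3-benzyloxy group, which sets the 4β (3,4-trans) centre.

Step 8
Reactants: 9 deca-O-benzyl epicatechin-(4β→8)-catechin (1.5 equiv); 8 8-bromo-4β-(2-ethoxyethoxy)-3,5,7,3',4'-penta-O-benzyl-(−)-epicatechin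
Product: 10 Tr–Br, 8-bromo-pentadeca-O-benzyl epicatechin-(4β→8)-epicatechin-(4β→8)-catechin (bromine on C8 of the upper unit)
Conditions: TMSOTf (0.2 equiv), CH2Cl2, −78 °C
Reagents that add atoms: none
Why: The same Friedel–Crafts coupling, in which the bromine of 8 prevents self-condensation, C8 of the upper unit of 9 is the most nucleophilic free carbon, and the new C4 centre again forms anti to the neighbouring 3-benzyloxy group (4β).

Step 9
Reactants: 10 Tr–Br; 11 (E)-3-(tributylstannyl)prop-2-en-1-ol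
Product: 12 (E)-3-Tr-prop-2-en-1-ol
Conditions: Pd(P(t-Bu)3)2 (5 mol%), CsF, 1,4-dioxane, 90 °C
Reagents that add atoms: none
Why: Stille coupling in which the bulky, electron-rich phosphine lets zerovalent palladium insert into the hindered, electron-rich C8–Br bond, fluoride activates the stannane, and the alkenyl group is transferred with retention of its E geometry.

Step 10
Reactants: 12 (E)-3-Tr-prop-2-en-1-ol
Product: 13 [(2S,3S)-3-Tr-oxiran-2-yl]methanol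
Conditions: Ti(OiPr)4 (10 mol%), L-(+)-diethyl tartrate (12 mol%), t-BuOOH, 4 Å molecular sieves, CH2Cl2, −25 °C
Reagents that add atoms: tert-butyl hydroperoxide, CC(C)(C)OO
Why: Sharpless asymmetric epoxidation in which the allylic alcohol binds to the catalyst formed from Ti(OiPr)4 and the tartrate, and L-(+)-diethyl tartrate directs oxygen to the face that gives the (2S,3S)-trans-epoxide, fixing the future C3 and, after inversion in step 13, the future C4.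

Step 11
Reactants: 13 [(2S,3S)-3-Tr-oxiran-2-yl]methanol
Product: 14 tert-butyl{[(2S,3S)-3-Tr-oxiran-2-yl]methoxy}diphenylsilane
Conditions: TBDPSCl, imidazole, CH2Cl2, 0 °C
Reagents that add atoms: tert-butyl(chloro)diphenylsilane, CC(C)(C)[Si](Cl)(c1ccccc1)c1ccccc1
Why: Silylation of the primary alcohol under basic, Lewis-acid-free conditions keeps the labile epoxide intact and removes both the acidic proton and the Payne rearrangement pathway before the organolithium step.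

Step 12
Reactants: 15 1,3,5-trifluorobenzene
Product: 17 1,3-bis(benzyloxy)-5-fluorobenzene, via 1-(benzyloxy)-3,5-difluorobenzene 16 (not isolated)
Conditions: BnOH (2.05 equiv), NaH, NMP, 0 to 80 °C
Reagents that add atoms: benzyl alcohol, OCc1ccccc1
Why: Twofold SNAr by sodium benzyloxide in which each displacement is activated by the remaining meta fluorines, while the third fluoride, on a ring that now bears two alkoxy groups and no other fluorine, is not displaced at this temperature.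

Step 13
Reactants: 17 1,3-bis(benzyloxy)-5-fluorobenzene (3 equiv); 14 tert-butyl{[(2S,3S)-3-Tr-oxiran-2-yl]methoxy}diphenylsilane
Product: 19 (2R,3S)-3-[2,4-bis(benzyloxy)-6-fluorophenyl]-1-[(tert-butyldiphenylsilyl)oxy]-3-Tr-propan-2-ol, via [2,4-bis(benzyloxy)-6-fluorophenyl]lithium 18 (not isolated)
Conditions: n-BuLi, THF, −78 °C; then 14, BF3·OEt2, −78 °C
Reagents that add atoms: none
Why: Fluorine and the flanking benzyloxy group direct lithiation to C2 of 17, and the aryllithium opens the BF3-activated trans-epoxide at its benzylic carbon, where the trioxygenated ring stabilises positive charge, from the face opposite the C–O bond (Lewis acid-assisted SN2-type epoxide opening with inversion), which sets the future C4 anti to O3.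

Step 14
Reactants: 19 (2R,3S)-3-[2,4-bis(benzyloxy)-6-fluorophenyl]-1-[(tert-butyldiphenylsilyl)oxy]-3-Tr-propan-2-ol
Product: 20 {[(2R,3S)-2-(benzyloxy)-3-[2,4-bis(benzyloxy)-6-fluorophenyl]-3-Tr-propyl]oxy}(tert-butyl)diphenylsilane
Conditions: BnBr (5 equiv), NaH, Bu4NI (cat.), THF–DMF, 0 °C
Reagents that add atoms: benzyl bromide, BrCc1ccccc1
Why: Williamson etherification of the future O3 alkoxide, which at 0 °C should be faster than SNAr on the non-activated fluoroarene and than silyl migration, blocks O3 so that it cannot form a five-membered ether later.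

Step 15
Reactants: 20 {[(2R,3S)-2-(benzyloxy)-3-[2,4-bis(benzyloxy)-6-fluorophenyl]-3-Tr-propyl]oxy}(tert-butyl)diphenylsilane
Product: 21 (2R,3S)-2-(benzyloxy)-3-[2,4-bis(benzyloxy)-6-fluorophenyl]-3-Tr-propan-1-ol
Conditions: TBAF, THF, 0 °C to rt
Reagents that add atoms: none
Why: Fluoride cleaves the Si–O bond of the primary silyl ether selectively, since benzyl ethers and the non-activated aryl fluoride are inert to TBAF at this temperature.

Step 16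
Reactants: 21 (2R,3S)-2-(benzyloxy)-3-[2,4-bis(benzyloxy)-6-fluorophenyl]-3-Tr-propan-1-ol
Product: 22 (2R,3S)-2-(benzyloxy)-3-[2,4-bis(benzyloxy)-6-fluorophenyl]-3-Tr-propanal
Conditions: Dess–Martin periodinane, NaHCO3, CH2Cl2, 0 °C
Reagents that add atoms: none
Why: Dess–Martin oxidation under buffered, non-basic conditions takes the primary alcohol to the aldehyde without epimerising the α-benzyloxy centre, and the crude aldehyde is used at once.

Step 17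
Reactants: 23 4-bromocatechol
Product: 24 4-bromo-1,2-bis(benzyloxy)benzene
Conditions: BnBr (2.2 equiv), K2CO3, DMF, rt
Reagents that add atoms: benzyl bromide, BrCc1ccccc1
Why: Williamson etherification of both phenols gives the protected ring B bromide.

Step 18
Reactants: 24 4-bromo-1,2-bis(benzyloxy)benzene; 22 (2R,3S)-2-(benzyloxy)-3-[2,4-bis(benzyloxy)-6-fluorophenyl]-3-Tr-propanal
Product: 26 (1R,2R,3S)-1-[3,4-bis(benzyloxy)phenyl]-2-(benzyloxy)-3-[2,4-bis(benzyloxy)-6-fluorophenyl]-3-Tr-propan-1-ol, via [3,4-bis(benzyloxy)phenyl]magnesium bromide 25 (not isolated)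
Conditions: Mg, THF, 40 °C; then 22 premixed with MgBr2·OEt2, CH2Cl2, −78 °C
Reagents that add atoms: none
Why: Grignard addition under Cram chelate control, in which magnesium bridges the aldehyde oxygen and the α-benzyloxy oxygen and the aryl group adds to the face of the chelate opposite the bulky diarylmethyl substituent, gives the 1,2-syn carbinol (new C2, R).

Step 19
Reactants: 26 (1R,2R,3S)-1-[3,4-bis(benzyloxy)phenyl]-2-(benzyloxy)-3-[2,4-bis(benzyloxy)-6-fluorophenyl]-3-Tr-propan-1-ol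
Product: 27 eicosa-O-benzyl epicatechin-(4β→8)-epicatechin-(4β→8)-epicatechin-(4β→8)-catechin (perbenzylated target tetramer)
Conditions: KH (1.2 equiv), 18-crown-6, THF, 0 °C; then DMPU, 60 °C
Reagents that add atoms: none
Why: KH deprotonates the only free hydroxyl to the potassium C2 alkoxide, which adds to the fluorine-bearing ortho carbon of the aryl group on C4 to give a Meisenheimer adduct, stabilised inductively by the two meta benzyloxy groups, and fluoride then leaves (addition–elimination SNAr). The closest known reaction type is the intramolecular SNAr etherification of a fluoroarene by a side-chain alkoxide, as used to close chroman and flavan rings. Ring C closes in a 6-exo mode, O1 bonding to C8a. No stereocentre is formed or broken: the C2–O bond stays intact, so the syn C2/C3 relation of 26 becomes the 2,3-cis relation of the ring and C4 keeps its trans relation to O3. The step needs attack by the C2 oxygen alone at a single aryl carbon, and the substrate secures this because every other oxygen is benzylated (no five-membered ether through O3) and the ring carries only one fluoride, whose displacement can only give the 5,7-dioxygenated ring A.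

Step 20
Reactants: 27 eicosa-O-benzyl epicatechin-(4β→8)-epicatechin-(4β→8)-epicatechin-(4β→8)-catechin
Product: 28 epicatechin-(4β→8)-epicatechin-(4β→8)-epicatechin-(4β→8)-catechin (the target)
Conditions: H2 (1 atm), Pd(OH)2/C, THF–MeOH–H2O, rt
Reagents that add atoms: none
Why: Hydrogenolysis on Pd(OH)2/C cleaves the twenty benzylic C–O bonds of the benzyl ethers, while the ring C ethers and the interflavan C–C bonds should not be reduced under these mild conditions and no stereocentre is involved.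

Compound list

1 | (+)-catechin, (2R,3S) | O[C@H]1Cc2c(O)cc(O)cc2O[C@@H]1c1ccc(O)c(O)c1 | starting material
2 | 5,7,3',4'-tetra-O-benzyl-(+)-catechin | c9ccccc9COc1cc(OCc9ccccc9)c2c(c1)O[C@H](c1ccc(OCc9ccccc9)c(OCc9ccccc9)c1)[C@@H](O)C2 | intermediate
3 | 3,5,7,3',4'-penta-O-benzyl-(+)-catechin | c9ccccc9COc1cc(OCc9ccccc9)c2c(c1)O[C@H](c1ccc(OCc9ccccc9)c(OCc9ccccc9)c1)[C@@H](OCc9ccccc9)C2 | intermediate
4 | (−)-epicatechin, (2R,3R) | Oc1cc(O)c2c(c1)O[C@H](c1ccc(O)c(O)c1)[C@H](O)C2 | starting material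
5 | 5,7,3',4'-tetra-O-benzyl-(−)-epicatechin | c9ccccc9COc1cc(OCc9ccccc9)c2c(c1)O[C@H](c1ccc(OCc9ccccc9)c(OCc9ccccc9)c1)[C@H](O)C2 | intermediate
6 | 3,5,7,3',4'-penta-O-benzyl-(−)-epicatechin | c9ccccc9COc1cc(OCc9ccccc9)c2c(c1)O[C@H](c1ccc(OCc9ccccc9)c(OCc9ccccc9)c1)[C@H](OCc9ccccc9)C2 | intermediate
7 | 4β-(2-ethoxyethoxy)-3,5,7,3',4'-penta-O-benzyl-(−)-epicatechin (C4 ether trans to O3) | c9ccccc9COc1cc(OCc9ccccc9)c2c(c1)O[C@H](c1ccc(OCc9ccccc9)c(OCc9ccccc9)c1)[C@H](OCc9ccccc9)[C@H]2OCCOCC | intermediate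
8 | 8-bromo-4β-(2-ethoxyethoxy)-3,5,7,3',4'-penta-O-benzyl-(−)-epicatechin | c9ccccc9COc1cc(OCc9ccccc9)c2c(c1Br)O[C@H](c1ccc(OCc9ccccc9)c(OCc9ccccc9)c1)[C@H](OCc9ccccc9)[C@H]2OCCOCC | intermediate
9 | deca-O-benzyl epicatechin-(4β→8)-catechin | c9ccccc9COc1cc(OCc9ccccc9)c2c(c1)O[C@H](c1ccc(OCc9ccccc9)c(OCc9ccccc9)c1)[C@H](OCc9ccccc9)[C@H]2c1c(OCc9ccccc9)cc(OCc9ccccc9)c2c1O[C@H](c1ccc(OCc9ccccc9)c(OCc9ccccc9)c1)[C@@H](OCc9ccccc9)C2 | intermediate
10 | Tr–Br, 8-bromo-pentadeca-O-benzyl epicatechin-(4β→8)-epicatechin-(4β→8)-catechin, bromine on C8 of the upper unit | Brc1c(OCc9ccccc9)cc(OCc9ccccc9)c2c1O[C@H](c1ccc(OCc9ccccc9)c(OCc9ccccc9)c1)[C@H](OCc9ccccc9)[C@H]2c1c(OCc9ccccc9)cc(OCc9ccccc9)c2c1O[C@H](c1ccc(OCc9ccccc9)c(OCc9ccccc9)c1)[C@H](OCc9ccccc9)[C@H]2c1c(OCc9ccccc9)cc(OCc9ccccc9)c2c1O[C@H](c1ccc(OCc9ccccc9)c(OCc9ccccc9)c1)[C@@H](OCc9ccccc9)C2 | intermediate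
11 | (E)-3-(tributylstannyl)prop-2-en-1-ol | OC/C=C/[Sn](CCCC)(CCCC)CCCC | starting material
12 | (E)-3-Tr-prop-2-en-1-ol | OC/C=C/c1c(OCc9ccccc9)cc(OCc9ccccc9)c2c1O[C@H](c1ccc(OCc9ccccc9)c(OCc9ccccc9)c1)[C@H](OCc9ccccc9)[C@H]2c1c(OCc9ccccc9)cc(OCc9ccccc9)c2c1O[C@H](c1ccc(OCc9ccccc9)c(OCc9ccccc9)c1)[C@H](OCc9ccccc9)[C@H]2c1c(OCc9ccccc9)cc(OCc9ccccc9)c2c1O[C@H](c1ccc(OCc9ccccc9)c(OCc9ccccc9)c1)[C@@H](OCc9ccccc9)C2 | intermediate
13 | [(2S,3S)-3-Tr-oxiran-2-yl]methanol (trans-epoxide) | OC[C@@H]1O[C@H]1c1c(OCc9ccccc9)cc(OCc9ccccc9)c2c1O[C@H](c1ccc(OCc9ccccc9)c(OCc9ccccc9)c1)[C@H](OCc9ccccc9)[C@H]2c1c(OCc9ccccc9)cc(OCc9ccccc9)c2c1O[C@H](c1ccc(OCc9ccccc9)c(OCc9ccccc9)c1)[C@H](OCc9ccccc9)[C@H]2c1c(OCc9ccccc9)cc(OCc9ccccc9)c2c1O[C@H](c1ccc(OCc9ccccc9)c(OCc9ccccc9)c1)[C@@H](OCc9ccccc9)C2 | intermediate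
14 | tert-butyl{[(2S,3S)-3-Tr-oxiran-2-yl]methoxy}diphenylsilane | CC(C)(C)[Si](c1ccccc1)(c1ccccc1)OC[C@@H]1O[C@H]1c1c(OCc9ccccc9)cc(OCc9ccccc9)c2c1O[C@H](c1ccc(OCc9ccccc9)c(OCc9ccccc9)c1)[C@H](OCc9ccccc9)[C@H]2c1c(OCc9ccccc9)cc(OCc9ccccc9)c2c1O[C@H](c1ccc(OCc9ccccc9)c(OCc9ccccc9)c1)[C@H](OCc9ccccc9)[C@H]2c1c(OCc9ccccc9)cc(OCc9ccccc9)c2c1O[C@H](c1ccc(OCc9ccccc9)c(OCc9ccccc9)c1)[C@@H](OCc9ccccc9)C2 | intermediate
15 | 1,3,5-trifluorobenzene | Fc1cc(F)cc(F)c1 | starting material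
16 | 1-(benzyloxy)-3,5-difluorobenzene | Fc1cc(F)cc(OCc2ccccc2)c1 | intermediate
17 | 1,3-bis(benzyloxy)-5-fluorobenzene | Fc1cc(OCc2ccccc2)cc(OCc2ccccc2)c1 | intermediate
18 | [2,4-bis(benzyloxy)-6-fluorophenyl]lithium | [Li]c1c(F)cc(OCc2ccccc2)cc1OCc2ccccc2 | intermediate
19 | (2R,3S)-3-[2,4-bis(benzyloxy)-6-fluorophenyl]-1-[(tert-butyldiphenylsilyl)oxy]-3-Tr-propan-2-ol | CC(C)(C)[Si](c1ccccc1)(c1ccccc1)OC[C@H](O)[C@H](c1c(F)cc(OCc9ccccc9)cc1OCc9ccccc9)c1c(OCc9ccccc9)cc(OCc9ccccc9)c2c1O[C@H](c1ccc(OCc9ccccc9)c(OCc9ccccc9)c1)[C@H](OCc9ccccc9)[C@H]2c1c(OCc9ccccc9)cc(OCc9ccccc9)c2c1O[C@H](c1ccc(OCc9ccccc9)c(OCc9ccccc9)c1)[C@H](OCc9ccccc9)[C@H]2c1c(OCc9ccccc9)cc(OCc9ccccc9)c2c1O[C@H](c1ccc(OCc9ccccc9)c(OCc9ccccc9)c1)[C@@H](OCc9ccccc9)C2 | intermediate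
20 | {[(2R,3S)-2-(benzyloxy)-3-[2,4-bis(benzyloxy)-6-fluorophenyl]-3-Tr-propyl]oxy}(tert-butyl)diphenylsilane | CC(C)(C)[Si](c1ccccc1)(c1ccccc1)OC[C@H](OCc9ccccc9)[C@H](c1c(F)cc(OCc9ccccc9)cc1OCc9ccccc9)c1c(OCc9ccccc9)cc(OCc9ccccc9)c2c1O[C@H](c1ccc(OCc9ccccc9)c(OCc9ccccc9)c1)[C@H](OCc9ccccc9)[C@H]2c1c(OCc9ccccc9)cc(OCc9ccccc9)c2c1O[C@H](c1ccc(OCc9ccccc9)c(OCc9ccccc9)c1)[C@H](OCc9ccccc9)[C@H]2c1c(OCc9ccccc9)cc(OCc9ccccc9)c2c1O[C@H](c1ccc(OCc9ccccc9)c(OCc9ccccc9)c1)[C@@H](OCc9ccccc9)C2 | intermediate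
21 | (2R,3S)-2-(benzyloxy)-3-[2,4-bis(benzyloxy)-6-fluorophenyl]-3-Tr-propan-1-ol | OC[C@H](OCc9ccccc9)[C@H](c1c(F)cc(OCc9ccccc9)cc1OCc9ccccc9)c1c(OCc9ccccc9)cc(OCc9ccccc9)c2c1O[C@H](c1ccc(OCc9ccccc9)c(OCc9ccccc9)c1)[C@H](OCc9ccccc9)[C@H]2c1c(OCc9ccccc9)cc(OCc9ccccc9)c2c1O[C@H](c1ccc(OCc9ccccc9)c(OCc9ccccc9)c1)[C@H](OCc9ccccc9)[C@H]2c1c(OCc9ccccc9)cc(OCc9ccccc9)c2c1O[C@H](c1ccc(OCc9ccccc9)c(OCc9ccccc9)c1)[C@@H](OCc9ccccc9)C2 | intermediate
22 | (2R,3S)-2-(benzyloxy)-3-[2,4-bis(benzyloxy)-6-fluorophenyl]-3-Tr-propanal | O=C[C@H](OCc9ccccc9)[C@H](c1c(F)cc(OCc9ccccc9)cc1OCc9ccccc9)c1c(OCc9ccccc9)cc(OCc9ccccc9)c2c1O[C@H](c1ccc(OCc9ccccc9)c(OCc9ccccc9)c1)[C@H](OCc9ccccc9)[C@H]2c1c(OCc9ccccc9)cc(OCc9ccccc9)c2c1O[C@H](c1ccc(OCc9ccccc9)c(OCc9ccccc9)c1)[C@H](OCc9ccccc9)[C@H]2c1c(OCc9ccccc9)cc(OCc9ccccc9)c2c1O[C@H](c1ccc(OCc9ccccc9)c(OCc9ccccc9)c1)[C@@H](OCc9ccccc9)C2 | intermediate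
23 | 4-bromocatechol | Oc1ccc(Br)cc1O | starting material
24 | 4-bromo-1,2-bis(benzyloxy)benzene | Brc1ccc(OCc2ccccc2)c(OCc2ccccc2)c1 | intermediate
25 | [3,4-bis(benzyloxy)phenyl]magnesium bromide | Br[Mg]c1ccc(OCc2ccccc2)c(OCc2ccccc2)c1 | intermediate
26 | (1R,2R,3S)-1-[3,4-bis(benzyloxy)phenyl]-2-(benzyloxy)-3-[2,4-bis(benzyloxy)-6-fluorophenyl]-3-Tr-propan-1-ol (syn C2 carbinol; precursor of the key step) | O[C@H](c1ccc(OCc9ccccc9)c(OCc9ccccc9)c1)[C@H](OCc9ccccc9)[C@H](c1c(F)cc(OCc9ccccc9)cc1OCc9ccccc9)c1c(OCc9ccccc9)cc(OCc9ccccc9)c2c1O[C@H](c1ccc(OCc9ccccc9)c(OCc9ccccc9)c1)[C@H](OCc9ccccc9)[C@H]2c1c(OCc9ccccc9)cc(OCc9ccccc9)c2c1O[C@H](c1ccc(OCc9ccccc9)c(OCc9ccccc9)c1)[C@H](OCc9ccccc9)[C@H]2c1c(OCc9ccccc9)cc(OCc9ccccc9)c2c1O[C@H](c1ccc(OCc9ccccc9)c(OCc9ccccc9)c1)[C@@H](OCc9ccccc9)C2 | intermediate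
27 | eicosa-O-benzyl epicatechin-(4β→8)-epicatechin-(4β→8)-epicatechin-(4β→8)-catechin (product of the key step; top unit 2,3-cis-3,4-trans) | c9ccccc9COc1cc(OCc9ccccc9)c2c(c1)O[C@H](c1ccc(OCc9ccccc9)c(OCc9ccccc9)c1)[C@H](OCc9ccccc9)[C@H]2c1c(OCc9ccccc9)cc(OCc9ccccc9)c2c1O[C@H](c1ccc(OCc9ccccc9)c(OCc9ccccc9)c1)[C@H](OCc9ccccc9)[C@H]2c1c(OCc9ccccc9)cc(OCc9ccccc9)c2c1O[C@H](c1ccc(OCc9ccccc9)c(OCc9ccccc9)c1)[C@H](OCc9ccccc9)[C@H]2c1c(OCc9ccccc9)cc(OCc9ccccc9)c2c1O[C@H](c1ccc(OCc9ccccc9)c(OCc9ccccc9)c1)[C@@H](OCc9ccccc9)C2 | intermediate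
28 | epicatechin-(4β→8)-epicatechin-(4β→8)-epicatechin-(4β→8)-catechin, the free tetramer | Oc1cc(O)c2c(c1)O[C@H](c1ccc(O)c(O)c1)[C@H](O)[C@H]2c1c(O)cc(O)c2c1O[C@H](c1ccc(O)c(O)c1)[C@H](O)[C@H]2c1c(O)cc(O)c2c1O[C@H](c1ccc(O)c(O)c1)[C@H](O)[C@H]2c1c(O)cc(O)c2c1O[C@H](c1ccc(O)c(O)c1)[C@@H](O)C2 | target

Total step count: 20.
Longest linear sequence: 15 steps, from (−)-epicatechin 4 to 28 through steps 3, 4, 5, 6, 8, 9, 10, 11, 13, 14, 15, 16, 18, 19 and 20.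

Steps most likely to fail

Step 13. The BF3-bound epoxide sits next to a 2,4,6-trioxygenated ring and may ionise before the aryllithium arrives. Attack would then no longer be confined to the face opposite the C–O bond, which erodes the C4 configuration, or a 1,2-hydride shift to a carbonyl compound could take over. The fallback sets out from 18 and 14 and comes back at 19. It leaves out the Lewis acid and makes the bond by a CuI-catalysed SN2 displacement: 18 is transmetalated with MgBr2·OEt2 at −78 °C to [2,4-bis(benzyloxy)-6-fluorophenyl]magnesium bromide F1, which should open 14 with CuI (10 mol%) in THF at −40 °C with inversion at the benzylic carbon and give 19.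

Step 10. The newly formed, very electron-rich benzylic epoxide may be opened by isopropanol, tartrate or hydroperoxide under the Lewis-acidic Ti(OiPr)4, so that little epoxy alcohol survives. The fallback sets out from 12 and comes back at 14. It reverses the order of protection and oxidation and avoids the metal: 12 is silylated (TBDPSCl, imidazole, CH2Cl2) to tert-butyl(diphenyl){[(E)-3-Tr-prop-2-en-1-yl]oxy}silane F2. F2 is then epoxidised by the dioxirane formed from the L-fructose-derived Shi ketone and KHSO5 (as 2KHSO5·KHSO4·K2SO4) in K2CO3-buffered MeCN–dimethoxymethane–water at 0 °C. This Shi epoxidation, run with the ketone enantiomer opposite to the usual D-fructose one, should give the (2S,3S)-epoxide 14 directly.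

Step 19. The fluoride to be displaced sits on a ring with two donor substituents, so ring closure may be slow enough for base-induced elimination of benzyloxide across C3–C4, or other decay of the alkoxide, to compete. The fallback sets out from 14 and 15 and comes back at 27; it carries a more electrophilic ring through the closure and brings in O5 and O7 afterwards. 15 is lithiated (n-BuLi, THF, −78 °C) to (2,4,6-trifluorophenyl)lithium F3, which should open 14 with BF3·OEt2 to (2R,3S)-1-[(tert-butyldiphenylsilyl)oxy]-3-Tr-3-(2,4,6-trifluorophenyl)propan-2-ol F4. F4 is benzylated without a strong base (BnBr, Ag2O), to avoid a five-membered SNAr ether on the activated ring, which should give {[(2R,3S)-2-(benzyloxy)-3-Tr-3-(2,4,6-trifluorophenyl)propyl]oxy}(tert-butyl)diphenylsilane F5. HF·pyridine should then free (2R,3S)-2-(benzyloxy)-3-Tr-3-(2,4,6-trifluorophenyl)propan-1-ol F6, and Dess–Martin oxidation should give (2R,3S)-2-(benzyloxy)-3-Tr-3-(2,4,6-trifluorophenyl)propanal F7. Chelation-controlled addition of 25 should give the syn carbinol (1R,2R,3S)-1-[3,4-bis(benzyloxy)phenyl]-2-(benzyloxy)-3-Tr-3-(2,4,6-trifluorophenyl)propan-1-ol F8. KH in THF at 0 °C should close ring C to the perbenzylated tetramer whose top unit has a 5,7-difluoro ring A F9. NaOCH2Ph (from BnOH and NaH) in DMPU at 100 to 140 °C should replace first the less hindered 7-fluoride, giving the perbenzylated tetramer whose top unit has a 7-benzyloxy-5-fluoro ring A F10, and then the 5-fluoride, which gives 27.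

Further compounds

F1 | step 13 | [2,4-bis(benzyloxy)-6-fluorophenyl]magnesium bromide | Br[Mg]c1c(F)cc(OCc2ccccc2)cc1OCc2ccccc2
F2 | step 10 | tert-butyl(diphenyl){[(E)-3-Tr-prop-2-en-1-yl]oxy}silane | CC(C)(C)[Si](c1ccccc1)(c1ccccc1)OC/C=C/c1c(OCc9ccccc9)cc(OCc9ccccc9)c2c1O[C@H](c1ccc(OCc9ccccc9)c(OCc9ccccc9)c1)[C@H](OCc9ccccc9)[C@H]2c1c(OCc9ccccc9)cc(OCc9ccccc9)c2c1O[C@H](c1ccc(OCc9ccccc9)c(OCc9ccccc9)c1)[C@H](OCc9ccccc9)[C@H]2c1c(OCc9ccccc9)cc(OCc9ccccc9)c2c1O[C@H](c1ccc(OCc9ccccc9)c(OCc9ccccc9)c1)[C@@H](OCc9ccccc9)C2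
F3 | step 19 | (2,4,6-trifluorophenyl)lithium | [Li]c1c(F)cc(F)cc1F
F4 | step 19 | (2R,3S)-1-[(tert-butyldiphenylsilyl)oxy]-3-Tr-3-(2,4,6-trifluorophenyl)propan-2-ol | CC(C)(C)[Si](c1ccccc1)(c1ccccc1)OC[C@H](O)[C@H](c1c(F)cc(F)cc1F)c1c(OCc9ccccc9)cc(OCc9ccccc9)c2c1O[C@H](c1ccc(OCc9ccccc9)c(OCc9ccccc9)c1)[C@H](OCc9ccccc9)[C@H]2c1c(OCc9ccccc9)cc(OCc9ccccc9)c2c1O[C@H](c1ccc(OCc9ccccc9)c(OCc9ccccc9)c1)[C@H](OCc9ccccc9)[C@H]2c1c(OCc9ccccc9)cc(OCc9ccccc9)c2c1O[C@H](c1ccc(OCc9ccccc9)c(OCc9ccccc9)c1)[C@@H](OCc9ccccc9)C2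
F5 | step 19 | {[(2R,3S)-2-(benzyloxy)-3-Tr-3-(2,4,6-trifluorophenyl)propyl]oxy}(tert-butyl)diphenylsilane | CC(C)(C)[Si](c1ccccc1)(c1ccccc1)OC[C@H](OCc9ccccc9)[C@H](c1c(F)cc(F)cc1F)c1c(OCc9ccccc9)cc(OCc9ccccc9)c2c1O[C@H](c1ccc(OCc9ccccc9)c(OCc9ccccc9)c1)[C@H](OCc9ccccc9)[C@H]2c1c(OCc9ccccc9)cc(OCc9ccccc9)c2c1O[C@H](c1ccc(OCc9ccccc9)c(OCc9ccccc9)c1)[C@H](OCc9ccccc9)[C@H]2c1c(OCc9ccccc9)cc(OCc9ccccc9)c2c1O[C@H](c1ccc(OCc9ccccc9)c(OCc9ccccc9)c1)[C@@H](OCc9ccccc9)C2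
F6 | step 19 | (2R,3S)-2-(benzyloxy)-3-Tr-3-(2,4,6-trifluorophenyl)propan-1-ol | OC[C@H](OCc9ccccc9)[C@H](c1c(F)cc(F)cc1F)c1c(OCc9ccccc9)cc(OCc9ccccc9)c2c1O[C@H](c1ccc(OCc9ccccc9)c(OCc9ccccc9)c1)[C@H](OCc9ccccc9)[C@H]2c1c(OCc9ccccc9)cc(OCc9ccccc9)c2c1O[C@H](c1ccc(OCc9ccccc9)c(OCc9ccccc9)c1)[C@H](OCc9ccccc9)[C@H]2c1c(OCc9ccccc9)cc(OCc9ccccc9)c2c1O[C@H](c1ccc(OCc9ccccc9)c(OCc9ccccc9)c1)[C@@H](OCc9ccccc9)C2
F7 | step 19 | (2R,3S)-2-(benzyloxy)-3-Tr-3-(2,4,6-trifluorophenyl)propanal | O=C[C@H](OCc9ccccc9)[C@H](c1c(F)cc(F)cc1F)c1c(OCc9ccccc9)cc(OCc9ccccc9)c2c1O[C@H](c1ccc(OCc9ccccc9)c(OCc9ccccc9)c1)[C@H](OCc9ccccc9)[C@H]2c1c(OCc9ccccc9)cc(OCc9ccccc9)c2c1O[C@H](c1ccc(OCc9ccccc9)c(OCc9ccccc9)c1)[C@H](OCc9ccccc9)[C@H]2c1c(OCc9ccccc9)cc(OCc9ccccc9)c2c1O[C@H](c1ccc(OCc9ccccc9)c(OCc9ccccc9)c1)[C@@H](OCc9ccccc9)C2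
F8 | step 19 | (1R,2R,3S)-1-[3,4-bis(benzyloxy)phenyl]-2-(benzyloxy)-3-Tr-3-(2,4,6-trifluorophenyl)propan-1-ol | O[C@H](c1ccc(OCc9ccccc9)c(OCc9ccccc9)c1)[C@H](OCc9ccccc9)[C@H](c1c(F)cc(F)cc1F)c1c(OCc9ccccc9)cc(OCc9ccccc9)c2c1O[C@H](c1ccc(OCc9ccccc9)c(OCc9ccccc9)c1)[C@H](OCc9ccccc9)[C@H]2c1c(OCc9ccccc9)cc(OCc9ccccc9)c2c1O[C@H](c1ccc(OCc9ccccc9)c(OCc9ccccc9)c1)[C@H](OCc9ccccc9)[C@H]2c1c(OCc9ccccc9)cc(OCc9ccccc9)c2c1O[C@H](c1ccc(OCc9ccccc9)c(OCc9ccccc9)c1)[C@@H](OCc9ccccc9)C2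
F9 | step 19 | perbenzylated tetramer with 5,7-difluoro ring A on the top unit | Fc1cc(F)c2c(c1)O[C@H](c1ccc(OCc9ccccc9)c(OCc9ccccc9)c1)[C@H](OCc9ccccc9)[C@H]2c1c(OCc9ccccc9)cc(OCc9ccccc9)c2c1O[C@H](c1ccc(OCc9ccccc9)c(OCc9ccccc9)c1)[C@H](OCc9ccccc9)[C@H]2c1c(OCc9ccccc9)cc(OCc9ccccc9)c2c1O[C@H](c1ccc(OCc9ccccc9)c(OCc9ccccc9)c1)[C@H](OCc9ccccc9)[C@H]2c1c(OCc9ccccc9)cc(OCc9ccccc9)c2c1O[C@H](c1ccc(OCc9ccccc9)c(OCc9ccccc9)c1)[C@@H](OCc9ccccc9)C2
F10 | step 19 | perbenzylated tetramer with 7-benzyloxy-5-fluoro ring A on the top unit | c9ccccc9COc1cc(F)c2c(c1)O[C@H](c1ccc(OCc9ccccc9)c(OCc9ccccc9)c1)[C@H](OCc9ccccc9)[C@H]2c1c(OCc9ccccc9)cc(OCc9ccccc9)c2c1O[C@H](c1ccc(OCc9ccccc9)c(OCc9ccccc9)c1)[C@H](OCc9ccccc9)[C@H]2c1c(OCc9ccccc9)cc(OCc9ccccc9)c2c1O[C@H](c1ccc(OCc9ccccc9)c(OCc9ccccc9)c1)[C@H](OCc9ccccc9)[C@H]2c1c(OCc9ccccc9)cc(OCc9ccccc9)c2c1O[C@H](c1ccc(OCc9ccccc9)c(OCc9ccccc9)c1)[C@@H](OCc9ccccc9)C2
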